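The seven-membered ring is disconnected to a trans-fused cyclohexenone plus one carbon: C9 is inserted between the carbonyl carbon C8 and C10. In one operation dibromocarbene adds to the C8=C10 silyl enol ether of the cross-conjugated 2-silyloxy diene 17 and the dibromocyclopropane opens, forming C8–C9 and C9–C10 and turning the six-membered ring (C5, C6, C7, C8, C10, C1) into the cycloheptadienone 19. The step exploits that C1 is quaternary: the C6=C7–C8=O enone has a single α′ methylene, C10, so kinetic enolisation fixes the site of insertion. Precursor 17 is a trans-hydrindane diene carrying the C1 methyl and the C4 isopropyl and triethylsilyloxy groups, with C1, C4 and C5 already set.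

Key step: step 9

Locants: C1 = methyl-bearing ring-fusion carbon, C2/C3 = cyclopentane CH2, C4 = isopropyl carbinol carbon, C5 = ring-fusion CH, C6 = acyloxy carbon, C7 = CH2, C8 = methyl carbinol carbon, C9=C10 = alkene (C10 bonded to C1).

Remark on names and acidity: these are daucane locants. By von Baeyer rules 19 is a 3-bromobicyclo[5.3.0]deca-2,5-dien-4-one, with the ketone and bromoalkene in the seven-membered ring. C5–H is a γ-hydrogen of the enone and is also acidic, so the α′ regiochemistry of step 8 rests on kinetic control.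

Assumption: the ligand antipode in step 2 is the one that gives the (R) quaternary centre; any minor enantiomer is removed by recrystallisation of triol 24 or of 29.

Step 1
Reactants: 1 3-ethoxycyclopent-2-en-1-one; 2 (2-methylprop-2-en-1-yl)magnesium chloride
Product: 4 3-(2-methylprop-2-en-1-yl)cyclopent-2-en-1-one, via magnesium alkoxide 3 (not isolated)
Conditions: THF, 0 °C; then 1 M HCl, 0 °C, short contact
Reagents that add atoms: none
Why: Stork–Danheiser transposition, in which the Grignard reagent adds 1,2 to the vinylogous ester carbonyl and cold dilute acid hydrolyses the enol ether with loss of the tertiary allylic hydroxyl to give the 3-substituted enone; no stereocentre is formed, and the brief acid contact should keep the skipped alkene out of conjugation.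

Step 2
Reactants: 4 3-(2-methylprop-2-en-1-yl)cyclopent-2-en-1-one
Product: 6 triethyl{[(3R)-3-methyl-3-(2-methylprop-2-en-1-yl)cyclopent-1-en-1-yl]oxy}silane, via aluminium enolate 5 (not isolated)
Conditions: Me3Al, Cu(OTf)2 (cat.), enantiopure sulfonate-bearing imidazolinium salt (NHC precursor) premetalated with Ag2O (cat.), THF, −78 °C; then Et3SiOTf, −78 to 0 °C
Reagents that add atoms: trimethylaluminium, C[Al](C)C; triethylsilyl trifluoromethanesulfonate, CC[Si](CC)(CC)OC(=O)... written correctly as CC[Si](CC)(CC)OS(=O)(=O)C(F)(F)F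
Why: Copper-catalysed asymmetric conjugate addition of a trialkylaluminium to a β-substituted cyclopentenone, in which the chiral NHC–copper species delivers methyl to one enone face and so sets the quaternary C1 as (R), while O-silylation of the aluminium enolate by the silyl triflate stores the C4=C5 enolate regiochemistry for step 3.

Step 3
Reactants: 6 triethyl{[(3R)-3-methyl-3-(2-methylprop-2-en-1-yl)cyclopent-1-en-1-yl]oxy}silane
Product: 7 (2S,3R)-2-(dimethoxymethyl)-3-methyl-3-(2-methylprop-2-en-1-yl)cyclopentan-1-one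
Conditions: HC(OMe)3, Me3SiOTf (cat.), CH2Cl2, −78 °C; Et3N quench
Reagents that add atoms: trimethyl orthoformate, COC(OC)OC
Why: Mukaiyama-type addition of the silyl enol ether to the dimethoxycarbenium ion released from the orthoester, in which the electrophile enters C5 anti to the larger C1 substituent (methallyl versus methyl) and the same arrangement is the more stable one at this epimerisable centre, so the acetal carbon C6 should end up trans to C10.

Step 4
Reactants: 7 (2S,3R)-2-(dimethoxymethyl)-3-methyl-3-(2-methylprop-2-en-1-yl)cyclopentan-1-one; 8 isopropylmagnesium chloride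
Product: 9 (1R,2R,3R)-2-(dimethoxymethyl)-3-methyl-3-(2-methylprop-2-en-1-yl)-1-(propan-2-yl)cyclopentan-1-ol
Conditions: anhydrous CeCl3, THF, −78 to 0 °C; aq. NH4Cl
Reagents that add atoms: none
Why: Organocerium 1,2-addition, which suppresses enolisation and β-hydride reduction at the hindered ketone, with the isopropyl group attacking C4 from the face anti to the adjacent C5 acetal substituent so that the new hydroxyl is cis to C6 and to the C1 methyl.

Step 5
Reactants: 9 (1R,2R,3R)-2-(dimethoxymethyl)-3-methyl-3-(2-methylprop-2-en-1-yl)-1-(propan-2-yl)cyclopentan-1-ol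
Product: 10 triethyl{[(1R,2R,3R)-2-(dimethoxymethyl)-3-methyl-3-(2-methylprop-2-en-1-yl)-1-(propan-2-yl)cyclopentyl]oxy}silane
Conditions: KHMDS, THF, −78 °C; then Et3SiCl, −78 °C to rt
Reagents that add atoms: chlorotriethylsilane, CC[Si](Cl)(CC)CC
Why: O-silylation of a preformed potassium alkoxide, which lets the hindered tertiary oxygen take up the silyl chloride under basic conditions that leave the acetal and all stereocentres untouched.

Step 6
Reactants: 10 triethyl{[(1R,2R,3R)-2-(dimethoxymethyl)-3-methyl-3-(2-methylprop-2-en-1-yl)-1-(propan-2-yl)cyclopentyl]oxy}silane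
Product: 12 1-[(1R,2R,3R)-2-(dimethoxymethyl)-1-methyl-3-(propan-2-yl)-3-(triethylsilyloxy)cyclopentyl]propan-2-one, via ozonide 11 (not isolated)
Conditions: O3, CH2Cl2, −78 °C (indicator end point); then PPh3, −78 °C to rt
Reagents that add atoms: ozone, [O-][O+]=O
Why: Ozonolysis with reductive work-up, in which the 1,1-disubstituted alkene is the only site that reacts quickly with ozone at low temperature and the ozonide is reduced by the phosphine to the methyl ketone (C8=O, with C7 as its methyl) without touching a stereocentre.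

Step 7
Reactants: 12 1-[(1R,2R,3R)-2-(dimethoxymethyl)-1-methyl-3-(propan-2-yl)-3-(triethylsilyloxy)cyclopentyl]propan-2-one
Product: 15 (3R,3aR,7aR)-7a-methyl-3-(propan-2-yl)-3-(triethylsilyloxy)-1,2,3,3a,7,7a-hexahydro-6H-inden-6-one, via keto aldehyde 13 (not isolated), via aldol 14 (not isolated)
Conditions: PPTS, acetone/H2O, 40 °C; extractive work-up; then Bn2NH·TFA, toluene, 50 °C
Reagents that add atoms: none
Why: Acetal hydrolysis followed by an ammonium-salt-mediated intramolecular aldol condensation, in which the ketone methyl C7 is the only nucleophilic carbon that can reach the aldehyde C6 through a six-membered transition state, dehydration gives the C6=C7 enone, and the trans ring fusion follows from the trans disposition of C6 and C10 set in steps 3 and 4.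

Step 8
Reactants: 15 (3R,3aR,7aR)-7a-methyl-3-(propan-2-yl)-3-(triethylsilyloxy)-1,2,3,3a,7,7a-hexahydro-6H-inden-6-one
Product: 17 {[(3R,3aR,7aR)-7a-methyl-3-(propan-2-yl)-3-(triethylsilyloxy)-2,3,3a,7a-tetrahydro-1H-inden-6-yl]oxy}trimethylsilane, via lithium dienolate 16 (not isolated)
Conditions: LDA, THF, −78 °C; then Me3SiCl, −78 to 0 °C; pentane, filtration, used crude
Reagents that add atoms: chlorotrimethylsilane, C[Si](C)(C)Cl
Why: Kinetic enolate formation and O-silylation, in which the bulky amide base removes an α′ proton at C10 at low temperature faster than the hindered γ proton at C5, so trapping on oxygen gives the cross-conjugated dienol ether with C5 untouched.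

Step 9
Reactants: 17 {[(3R,3aR,7aR)-7a-methyl-3-(propan-2-yl)-3-(triethylsilyloxy)-2,3,3a,7a-tetrahydro-1H-inden-6-yl]oxy}trimethylsilane
Product: 19 (3R,3aR,8aS)-7-bromo-8a-methyl-3-(propan-2-yl)-3-(triethylsilyloxy)-2,3,3a,8a-tetrahydroazulen-6(1H)-one, via dibromocyclopropane 18 (not isolated)
Conditions: CHBr3, KOt-Bu, pentane, −20 °C to rt; then 40 °C
Reagents that add atoms: bromoform, BrC(Br)Br
Why: Dibromocarbene, formed by α-elimination from bromoform, adds in a cheletropic [2+1] fashion to the electron-rich C8=C10 enol ether, and the siloxy dibromocyclopropane 18 then loses bromide in a disrotatory two-electron electrocyclic opening that breaks the old C8–C10 bond and gives a silyloxyallyl cation, which bromide desilylates to the 2-bromo enone. The closest known reaction type is the dihalocarbene one-carbon ring enlargement of cyclic trimethylsilyl enol ethers to 2-halocycloalkenones. The three-membered ring is closed by the [2+1] cycloaddition, and the seven-membered ring arises from it by ring enlargement (electrocyclic cleavage of the shared bond), not by an end-to-end cyclisation. No stereocentre is created; C1, C4 and C5 are not involved and the trans fusion is kept. The step needs chemoselectivity for C8=C10 over C6=C7, which the far more nucleophilic oxygen-substituted double bond provides, and regiocontrol of the insertion, which is fixed by the enol ether position from step 8. Solid KOt-Bu in pentane is chosen so that the enol ether is cyclopropanated before the alkoxide can cleave it.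

Step 10
Reactants: 19 (3R,3aR,8aS)-7-bromo-8a-methyl-3-(propan-2-yl)-3-(triethylsilyloxy)-2,3,3a,8a-tetrahydroazulen-6(1H)-one
Product: 20 (3R,3aR,8aR)-8a-methyl-3-(propan-2-yl)-3-(triethylsilyloxy)-2,3,3a,8a-tetrahydroazulen-6(1H)-one
Conditions: Pd(OAc)2 (cat.), PPh3, HCO2H, Et3N, DMF, 60 °C
Reagents that add atoms: none
Why: Palladium-catalysed formate hydrogenolysis of a vinyl bromide, in which zerovalent palladium inserts into the activated C9–Br bond, formate replaces bromide and loses CO2, and C–H reductive elimination gives the parent dienone without touching the enone alkenes or the silyl ether.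

Step 11
Reactants: 20 (3R,3aR,8aR)-8a-methyl-3-(propan-2-yl)-3-(triethylsilyloxy)-2,3,3a,8a-tetrahydroazulen-6(1H)-one
Product: 22 (3R,3aS,4S,8aR)-4-hydroxy-8a-methyl-3-(propan-2-yl)-3-(triethylsilyloxy)-2,3,3a,4,5,8a-hexahydroazulen-6(1H)-one, via boryl ketone 21 (not isolated)
Conditions: B2pin2 (1.05 equiv), CuCl (cat.), NaOt-Bu (cat.), DPEphos (cat.), MeOH, THF, rt; then NaBO3·4H2O, THF/H2O, rt
Reagents that add atoms: sodium perborate, [Na+].[O-]OB=O
Why: Copper-catalysed conjugate borylation followed by perborate oxidation with retention, in which the boryl copper species adds to C6 (the β carbon that is not neopentyl) from the face anti to the C1 methyl, because a reagent on the methyl face would stand syn-pentane to it, so boron and then the C6 hydroxyl are cis to H5.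

Step 12
Reactants: 22 (3R,3aS,4S,8aR)-4-hydroxy-8a-methyl-3-(propan-2-yl)-3-(triethylsilyloxy)-2,3,3a,4,5,8a-hexahydroazulen-6(1H)-one
Product: 23 (3R,3aS,4S,6S,8aR)-6,8a-dimethyl-3-(propan-2-yl)-3-(triethylsilyloxy)-1,2,3,3a,4,5,6,8a-octahydroazulene-4,6-diol
Conditions: MeLi (excess), anhydrous CeCl3, THF, −78 °C; aq. NH4Cl
Reagents that add atoms: methyllithium, [Li]C
Why: Organocerium 1,2-addition to an enone carbonyl, in which methyl should approach C8 from the face of H5, away from the axial C1 methyl and the axial H6 and on the side of the metal alkoxide at C6, setting C8 with its methyl cis to the C6 oxygen and its hydroxyl trans to it.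

Step 13
Reactants: 23 (3R,3aS,4S,6S,8aR)-6,8a-dimethyl-3-(propan-2-yl)-3-(triethylsilyloxy)-1,2,3,3a,4,5,6,8a-octahydroazulene-4,6-diol
Product: 24 (3R,3aS,4S,6S,8aR)-6,8a-dimethyl-3-(propan-2-yl)-1,2,3,3a,4,5,6,8a-octahydroazulene-3,4,6-triol
Conditions: TBAF, THF, rt to 45 °C
Reagents that add atoms: none
Why: Fluoride-mediated desilylation, in which fluoride attacks the silicon of the tertiary triethylsilyl ether and frees the C4 hydroxyl under basic conditions that do not ionise the tertiary allylic alcohol.

Step 14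
Reactants: 25 vanillic acid
Product: 26 4-acetoxy-3-methoxybenzoic acid
Conditions: Ac2O, pyridine, rt; then H2O
Reagents that add atoms: acetic anhydride, CC(=O)OC(C)=O
Why: Phenol acetylation with acetic anhydride, any mixed anhydride at the carboxyl group being hydrolysed in the aqueous work-up, which masks the phenol for the acyl transfer.

Step 15
Reactants: 26 4-acetoxy-3-methoxybenzoic acid; 24 (3R,3aS,4S,6S,8aR)-6,8a-dimethyl-3-(propan-2-yl)-1,2,3,3a,4,5,6,8a-octahydroazulene-3,4,6-triol
Product: 28 [(3R,3aS,4S,6S,8aR)-3,6-dihydroxy-6,8a-dimethyl-3-(propan-2-yl)-1,2,3,3a,4,5,6,8a-octahydroazulen-4-yl] 4-acetoxy-3-methoxybenzoate, via acid chloride 27 (not isolated)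
Conditions: 26, (COCl)2, DMF (cat.), CH2Cl2, 0 °C to rt, evaporation; then 24, Et3N, DMAP, CH2Cl2, 0 °C to rt
Reagents that add atoms: none
Why: Acid chloride formation and DMAP-catalysed acylation, in which only the secondary C6 hydroxyl of the triol is acylated at a useful rate because the two tertiary hydroxyls are too hindered, and C6 keeps its configuration because its C–O bond is not broken.

Step 16
Reactants: 28 [(3R,3aS,4S,6S,8aR)-3,6-dihydroxy-6,8a-dimethyl-3-(propan-2-yl)-1,2,3,3a,4,5,6,8a-octahydroazulen-4-yl] 4-acetoxy-3-methoxybenzoate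
Product: 29 [(3R,3aS,4S,6S,8aR)-3,6-dihydroxy-6,8a-dimethyl-3-(propan-2-yl)-1,2,3,3a,4,5,6,8a-octahydroazulen-4-yl] 4-hydroxy-3-methoxybenzoate
Conditions: pyrrolidine, CH2Cl2, 0 °C
Reagents that add atoms: none
Why: Chemoselective aminolysis of an aryl acetate, which is far more electrophilic than the hindered secondary aroyl ester, so pyrrolidine should remove only the acetyl group.

Compound list
1 | 3-ethoxycyclopent-2-en-1-one | CCOC1=CC(=O)CC1 | starting material
2 | (2-methylprop-2-en-1-yl)magnesium chloride (methallylmagnesium chloride) | CC(=C)C[Mg]Cl | starting material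
3 | chloromagnesium 3-ethoxy-1-(2-methylprop-2-en-1-yl)cyclopent-2-en-1-olate (racemic 1,2-adduct, not isolated) | CCOC1=CC(CC(C)=C)(O[Mg]Cl)CC1 | intermediate
4 | 3-(2-methylprop-2-en-1-yl)cyclopent-2-en-1-one | CC(=C)CC1=CC(=O)CC1 | intermediate
5 | dimethylaluminium (3R)-3-methyl-3-(2-methylprop-2-en-1-yl)cyclopent-1-en-1-olate (not isolated) | C[Al](C)OC1=C[C@@](C)(CC(C)=C)CC1 | intermediate
6 | triethyl{[(3R)-3-methyl-3-(2-methylprop-2-en-1-yl)cyclopent-1-en-1-yl]oxy}silane | CC[Si](CC)(CC)OC1=C[C@@](C)(CC(C)=C)CC1 | intermediate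
7 | (2S,3R)-2-(dimethoxymethyl)-3-methyl-3-(2-methylprop-2-en-1-yl)cyclopentan-1-one (acetal trans to methallyl) | COC(OC)[C@@H]1[C@@](C)(CC(C)=C)CCC1=O | intermediate
8 | isopropylmagnesium chloride | CC(C)[Mg]Cl | starting material
9 | (1R,2R,3R)-2-(dimethoxymethyl)-3-methyl-3-(2-methylprop-2-en-1-yl)-1-(propan-2-yl)cyclopentan-1-ol (hydroxyl cis to the acetal and to the ring methyl) | COC(OC)[C@@H]1[C@@](C)(CC(C)=C)CC[C@@]1(O)C(C)C | intermediate
10 | triethyl{[(1R,2R,3R)-2-(dimethoxymethyl)-3-methyl-3-(2-methylprop-2-en-1-yl)-1-(propan-2-yl)cyclopentyl]oxy}silane | COC(OC)[C@@H]1[C@@](C)(CC(C)=C)CC[C@@]1(O[Si](CC)(CC)CC)C(C)C | intermediate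
11 | secondary ozonide of 10 (methallyl alkene converted into a 3-methyl-1,2,4-trioxolan-3-yl group; not isolated) | COC(OC)[C@@H]1[C@@](C)(CC2(C)OCOO2)CC[C@@]1(O[Si](CC)(CC)CC)C(C)C | intermediate
12 | 1-[(1R,2R,3R)-2-(dimethoxymethyl)-1-methyl-3-(propan-2-yl)-3-(triethylsilyloxy)cyclopentyl]propan-2-one | COC(OC)[C@@H]1[C@@](C)(CC(C)=O)CC[C@@]1(O[Si](CC)(CC)CC)C(C)C | intermediate
13 | (1R,2R,5R)-2-methyl-2-(2-oxopropyl)-5-(propan-2-yl)-5-(triethylsilyloxy)cyclopentane-1-carbaldehyde (not isolated) | O=C[C@@H]1[C@@](C)(CC(C)=O)CC[C@@]1(O[Si](CC)(CC)CC)C(C)C | intermediate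
14 | trans-fused aldol: 4-hydroxy-7a-methyl-3-(propan-2-yl)-3-(triethylsilyloxy)octahydro-6H-inden-6-one, carbinol configuration open (not isolated) | OC1CC(=O)C[C@@]2(C)CC[C@@](O[Si](CC)(CC)CC)(C(C)C)[C@H]12 | intermediate
15 | (3R,3aR,7aR)-7a-methyl-3-(propan-2-yl)-3-(triethylsilyloxy)-1,2,3,3a,7,7a-hexahydro-6H-inden-6-one (trans-fused; silyloxy cis to the angular methyl) | C1=CC(=O)C[C@@]2(C)CC[C@@](O[Si](CC)(CC)CC)(C(C)C)[C@H]12 | intermediate
16 | lithium dienolate of 15 (C8–O–Li, C8=C10, C6=C7; not isolated) | C1=CC(O[Li])=C[C@@]2(C)CC[C@@](O[Si](CC)(CC)CC)(C(C)C)[C@H]12 | intermediate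
17 | {[(3R,3aR,7aR)-7a-methyl-3-(propan-2-yl)-3-(triethylsilyloxy)-2,3,3a,7a-tetrahydro-1H-inden-6-yl]oxy}trimethylsilane (key-step precursor) | C1=CC(O[Si](C)(C)C)=C[C@@]2(C)CC[C@@](O[Si](CC)(CC)CC)(C(C)C)[C@H]12 | intermediate
18 | dibromocyclopropane adduct of 17 (CBr2 = C9 bridging C8 and C10, C8 bearing OSiMe3, cyclopropane configuration open; not isolated) | C1=CC2(O[Si](C)(C)C)C(Br)(Br)C2[C@@]3(C)CC[C@@](O[Si](CC)(CC)CC)(C(C)C)[C@H]13 | intermediate
19 | (3R,3aR,8aS)-7-bromo-8a-methyl-3-(propan-2-yl)-3-(triethylsilyloxy)-2,3,3a,8a-tetrahydroazulen-6(1H)-one (key-step product, trans-fused) | C1=CC(=O)C(Br)=C[C@@]2(C)CC[C@@](O[Si](CC)(CC)CC)(C(C)C)[C@H]12 | intermediate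
20 | (3R,3aR,8aR)-8a-methyl-3-(propan-2-yl)-3-(triethylsilyloxy)-2,3,3a,8a-tetrahydroazulen-6(1H)-one | C1=CC(=O)C=C[C@@]2(C)CC[C@@](O[Si](CC)(CC)CC)(C(C)C)[C@H]12 | intermediate
21 | C6 pinacolboronate of the 6,7-dihydro enone (boron cis to H5; not isolated) | CC1(C)OB(OC1(C)C)[C@H]2CC(=O)C=C[C@@]3(C)CC[C@@](O[Si](CC)(CC)CC)(C(C)C)[C@H]23 | intermediate
22 | (3R,3aS,4S,8aR)-4-hydroxy-8a-methyl-3-(propan-2-yl)-3-(triethylsilyloxy)-2,3,3a,4,5,8a-hexahydroazulen-6(1H)-one | O[C@H]1CC(=O)C=C[C@@]2(C)CC[C@@](O[Si](CC)(CC)CC)(C(C)C)[C@H]12 | intermediate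
23 | (3R,3aS,4S,6S,8aR)-6,8a-dimethyl-3-(propan-2-yl)-3-(triethylsilyloxy)-1,2,3,3a,4,5,6,8a-octahydroazulene-4,6-diol | O[C@H]1C[C@](C)(O)C=C[C@@]2(C)CC[C@@](O[Si](CC)(CC)CC)(C(C)C)[C@H]12 | intermediate
24 | (3R,3aS,4S,6S,8aR)-6,8a-dimethyl-3-(propan-2-yl)-1,2,3,3a,4,5,6,8a-octahydroazulene-3,4,6-triol | O[C@H]1C[C@](C)(O)C=C[C@@]2(C)CC[C@@](O)(C(C)C)[C@H]12 | intermediate
25 | vanillic acid (4-hydroxy-3-methoxybenzoic acid) | COc1cc(C(=O)O)ccc1O | starting material
26 | 4-acetoxy-3-methoxybenzoic acid | COc1cc(C(=O)O)ccc1OC(C)=O | intermediate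
27 | 4-acetoxy-3-methoxybenzoyl chloride (not isolated) | COc1cc(C(=O)Cl)ccc1OC(C)=O | intermediate
28 | [(3R,3aS,4S,6S,8aR)-3,6-dihydroxy-6,8a-dimethyl-3-(propan-2-yl)-1,2,3,3a,4,5,6,8a-octahydroazulen-4-yl] 4-acetoxy-3-methoxybenzoate | COc1cc(C(=O)O[C@H]2C[C@](C)(O)C=C[C@@]3(C)CC[C@@](O)(C(C)C)[C@H]23)ccc1OC(C)=O | intermediate
29 | [(3R,3aS,4S,6S,8aR)-3,6-dihydroxy-6,8a-dimethyl-3-(propan-2-yl)-1,2,3,3a,4,5,6,8a-octahydroazulen-4-yl] 4-hydroxy-3-methoxybenzoate (CNP0243386.2) | COc1cc(C(=O)O[C@H]2C[C@](C)(O)C=C[C@@]3(C)CC[C@@](O)(C(C)C)[C@H]23)ccc1O | target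

Total step count: 16. Longest linear sequence: 15 steps (steps 1–13, 15 and 16, from 1 to 29).

Steps most likely to fail

Step 9. The carbene may add to the C6=C7 bond instead, or tert-butoxide may strip the silyl group from the enol ether before cyclopropanation, so that the enone 15 is simply returned. The fallback sets out from 17 and keeps the same one-carbon insertion, but uses a carbenoid and an oxidative opening. Et2Zn/CH2I2 in CH2Cl2 (Simmons–Smith, Furukawa variant) should cyclopropanate the enol ether to the siloxy vinylcyclopropane F1. FeCl3 in DMF at 0 °C should then open it with ring enlargement (Ito–Saegusa) to the β-chloro ketone F2. NaOAc in MeOH should eliminate HCl and return to the route at dienone 20, bypassing 19 and step 10.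

Step 7. Once the aldehyde is free, enolisation toward C5 can expel the C4 silyloxy group or epimerise C5 before the ring closes, which would give an enal or the cis-fused enone. The fallback sets out from 12 and never frees the aldehyde. LDA/Me3SiCl at −78 °C should give the kinetic enol silane F3 at the ketone methyl group. Catalytic Me3SiOTf in CH2Cl2 at −78 °C should ionise the acetal, and the enol silane should close onto the oxocarbenium ion (intramolecular Mukaiyama acetal aldol) to give the β-methoxy ketone F4. DBU in CH2Cl2 should eliminate methanol and return to the route at 15.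

Step 12. Methyl transfer to the wrong face of the C8 carbonyl would give the C8 epimer. The fallback sets out from 22 and places oxygen, not carbon, on the open face. Et3SiCl/imidazole in DMF should give the bis-silyl ether F5, and Wittig methylenation (Ph3P=CH2, THF) should give the 8-methylene diene F6. mCPBA/NaHCO3 should epoxidise the exocyclic alkene from the same open face to give the spiro-epoxide F7. LiEt3BH should open the epoxide at its CH2 carbon to the tertiary alcohol F8, and TBAF should remove both silyl groups, returning to the route at triol 24.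

Further compounds
F1 | step 9 | siloxy vinylcyclopropane: CH2 (C9) bridging C8 and C10 of 17, C8 bearing OSiMe3, C6=C7 retained | C1=CC2(O[Si](C)(C)C)CC2[C@@]3(C)CC[C@@](O[Si](CC)(CC)CC)(C(C)C)[C@H]13
F2 | step 9 | trans-fused 10-chloro-6-en-8-one (β-chloro ketone, C10 configuration open) with C1 methyl and C4 isopropyl/triethylsilyloxy | C1=CC(=O)CC(Cl)[C@@]2(C)CC[C@@](O[Si](CC)(CC)CC)(C(C)C)[C@H]12
F3 | step 7 | kinetic trimethylsilyl enol ether of 12 at the ketone methyl group | COC(OC)[C@@H]1[C@@](C)(CC(=C)O[Si](C)(C)C)CC[C@@]1(O[Si](CC)(CC)CC)C(C)C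
F4 | step 7 | trans-fused 4-methoxy-7a-methyl-3-(propan-2-yl)-3-(triethylsilyloxy)octahydro-6H-inden-6-one (methoxy configuration open) | COC1CC(=O)C[C@@]2(C)CC[C@@](O[Si](CC)(CC)CC)(C(C)C)[C@H]12
F5 | step 12 | C6 triethylsilyl ether of 22 | CC[Si](CC)(CC)O[C@H]1CC(=O)C=C[C@@]2(C)CC[C@@](O[Si](CC)(CC)CC)(C(C)C)[C@H]12
F6 | step 12 | 8-methylene diene from F5 (C8=CH2, C9=C10) | CC[Si](CC)(CC)O[C@H]1CC(=C)C=C[C@@]2(C)CC[C@@](O[Si](CC)(CC)CC)(C(C)C)[C@H]12
F7 | step 12 | spiro-epoxide at C8 of F6, epoxide oxygen on the face of the C1 methyl | CC[Si](CC)(CC)O[C@H]1C[C@]3(OC3)C=C[C@@]2(C)CC[C@@](O[Si](CC)(CC)CC)(C(C)C)[C@H]12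
F8 | step 12 | C4,C6-bis(triethylsilyl) ether of triol 24 | CC[Si](CC)(CC)O[C@H]1C[C@](C)(O)C=C[C@@]2(C)CC[C@@](O[Si](CC)(CC)CC)(C(C)C)[C@H]12
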